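Ring C is cut at O1–C8a and C4–C4a, leaving a ring A aryne (C4a≡C8a) and a C2–C3–C4 unit that already carries both stereocentres. In the key step fluoride unmasks the aryne from an o-silylaryl triflate and a C2 alkoxide from its silyl ether. Oxygen adds to C8a, and the carbanion born at C4a closes ring C on a lactone carbonyl. The step exploits the C5 oxygen of ring A beside C4a, which polarises the triple bond. The precursor is an anti glycolate aldol adduct whose butane-2,3-diacetal lactone ties the C3 oxygen to C4. Acid, then MgI2, complete the target.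

Key step: step 11

Remark: the atoms of all fragments are named by the flavonoid numbering of the target (O1, C2, C3, C4, C4a, C5 to C8, C8a; ring B primed). Prenyl means 3-methylbut-2-en-1-yl. The target is (2R,3R), the trans series, which corresponds to the anti (R,R) 2,3-dioxygenated 3-arylpropanoyl unit.

**Ring A fragment (steps 1–5)**

Step 1
Reactants: 1 1,3-dimethoxybenzene; 2 prenyl bromide (1-bromo-3-methylbut-2-ene)
Product: 3 1,3-dimethoxy-2-prenylbenzene
Conditions: n-BuLi, THF, 0 °C → rt; then 2, 0 °C → rt
Reagents that add atoms: none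
Why: Directed ortho-metalation places lithium on the carbon between the two methoxy groups, and the aryllithium displaces the primary allylic bromide in an SN2 alkylation.

Step 2
Reactants: 3 1,3-dimethoxy-2-prenylbenzene
Product: 5 3,5-dimethoxy-4-prenylphenol, via pinacol boronate 4 (not isolated)
Conditions: [Ir(OMe)(cod)]2 (cat.), 4,4'-di-tert-butyl-2,2'-bipyridine (cat.), B2pin2, THF, 65 °C; then NaBO3·4H2O, THF/H2O, rt
Reagents that add atoms: bis(pinacolato)diboron, CC1(C)OB(OC1(C)C)B1OC(C)(C)C(C)(C)O1 (boryl group of 4); sodium perborate, [Na+].[O-]OB=O (phenol oxygen of 5)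
Why: Iridium-catalysed C–H borylation is governed by sterics and reaches only the C–H para to the prenyl group, the one position without an ortho substituent, and nucleophilic oxidation of the C–B bond by perborate gives the phenol without touching the trisubstituted alkene.

Step 3
Reactants: 5 3,5-dimethoxy-4-prenylphenol
Product: 6 3,5-dimethoxy-4-prenylphenyl N-isopropylcarbamate
Conditions: i-PrNCO, Et3N (cat.), CH2Cl2, rt
Reagents that add atoms: isopropyl isocyanate, CC(C)N=C=O
Why: Base-catalysed addition of the phenol to the isocyanate (carbamoylation) installs a strong ortho-directing group that mild base can later remove.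

Step 4
Reactants: 6 3,5-dimethoxy-4-prenylphenyl N-isopropylcarbamate
Product: 9 3,5-dimethoxy-4-prenyl-2-(trimethylsilyl)phenyl N-isopropylcarbamate, via N-silyl carbamate 7 (not isolated), via C-silylated N-silyl carbamate 8 (not isolated)
Conditions: TBSOTf, TMEDA, Et2O, 0 °C → rt; n-BuLi, TMEDA, −78 °C; TMSCl, −78 °C → rt; brief aq NaHSO4 work-up
Reagents that add atoms: tert-butyldimethylsilyl triflate, CC(C)(C)[Si](C)(C)OS(=O)(=O)C(F)(F)F (N-silyl group of 7 and 8); chlorotrimethylsilane, C[Si](C)(C)Cl
Why: Directed ortho-metalation: transient N-silylation masks the N–H, the carbamate and the adjacent methoxy group together direct lithiation to the carbon between them (the two such carbons are equivalent by symmetry, so no regiochemical question arises), TMSCl traps the aryllithium and the work-up hydrolyses the N–Si bond.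

Step 5
Reactants: 9 3,5-dimethoxy-4-prenyl-2-(trimethylsilyl)phenyl N-isopropylcarbamate
Product: 11 3,5-dimethoxy-4-prenyl-2-(trimethylsilyl)phenyl trifluoromethanesulfonate, via silylphenol 10 (not isolated)
Conditions: Et2NH, DBU, MeCN, 40 °C; then PhNTf2, rt
Reagents that add atoms: N-phenylbis(trifluoromethanesulfonimide), O=S(=O)(N(c1ccccc1)S(=O)(=O)C(F)(F)F)C(F)(F)F
Why: The secondary carbamate is cleaved by an E1cB elimination whose isocyanate is scavenged by Et2NH, and the phenoxide is sulfonylated in the same flask by PhNTf2, a sequence that stays basic and so avoids protodesilylation of the electron-rich arylsilane.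

**C2–C3–C4 fragment with ring B (steps 6–10)**

Step 6
Reactants: 12 (S)-3-chloropropane-1,2-diol; 13 butane-2,3-dione
Product: 14 (2S,5S,6S)-2-(chloromethyl)-5,6-dimethoxy-5,6-dimethyl-1,4-dioxane
Conditions: HC(OMe)3, camphorsulfonic acid (cat.), MeOH, reflux
Reagents that add atoms: trimethyl orthoformate, COC(OC)OC (source of the two methoxy groups, by way of methanol)
Why: Acid-catalysed butane-2,3-diacetal formation runs under thermodynamic control: the anomeric effect holds both methoxy groups axial and the chloromethyl group takes the equatorial place, so the S carbinol centre of 12 sets both acetal centres as S.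

Step 7
Reactants: 14 (2S,5S,6S)-2-(chloromethyl)-5,6-dimethoxy-5,6-dimethyl-1,4-dioxane
Product: 15 (2S,3S)-2,3-dimethoxy-2,3-dimethyl-5-methylidene-1,4-dioxane
Conditions: KOt-Bu, THF, rt → reflux
Reagents that add atoms: none
Why: E2 dehydrochlorination gives the exocyclic enol ether, which erases the carbinol stereocentre while the two acetal centres keep the chiral information.

Step 8
Reactants: 15 (2S,3S)-2,3-dimethoxy-2,3-dimethyl-5-methylidene-1,4-dioxane
Product: 16 (5S,6S)-5,6-dimethoxy-5,6-dimethyl-1,4-dioxan-2-one
Conditions: O3, CH2Cl2, −78 °C; then Me2S, −78 °C → rt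
Reagents that add atoms: ozone, [O-][O+]=O
Why: Ozonolysis cleaves the electron-rich 1,1-disubstituted enol ether and leaves its ring carbon as the lactone carbonyl, the acetal centres being untouched.

Step 9
Reactants: 17 vanillin (4-hydroxy-3-methoxybenzaldehyde)
Product: 18 3-methoxy-4-(methoxymethoxy)benzaldehyde
Conditions: MOMCl, i-Pr2NEt, CH2Cl2, 0 °C → rt
Reagents that add atoms: chloromethyl methyl ether, COCCl
Why: O-Alkylation of the phenol (Williamson-type ether synthesis) masks the only acidic and nucleophilic group of ring B as an acetal that survives strong base and fluoride.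

Step 10
Reactants: 16 (5S,6S)-5,6-dimethoxy-5,6-dimethyl-1,4-dioxan-2-one; 18 3-methoxy-4-(methoxymethoxy)benzaldehyde
Product: 20 (3R,5S,6S)-5,6-dimethoxy-3-{(R)-[3-methoxy-4-(methoxymethoxy)phenyl][(trimethylsilyl)oxy]methyl}-5,6-dimethyl-1,4-dioxan-2-one, via lithium aldolate 19 (not isolated)
Conditions: LiN(SiMe3)2, THF, −78 °C; 18, −78 °C, short contact; TMSCl, −78 → −20 °C; pH 7 buffer
Reagents that add atoms: chlorotrimethylsilane, C[Si](C)(C)Cl
Why: Lithium enolate aldol addition through a closed Zimmerman–Traxler transition state: the ring locks the enolate in the E(O) geometry, which gives the anti relation (future C2, R), the axial methoxy group on the acetal carbon 1,3 to the enolate carbon blocks one face so that the new substituent ends equatorial (future C3, R), and TMSCl traps the aldolate before it can revert.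

**Union and endgame (steps 11–13)**

Step 11
Reactants: 11 3,5-dimethoxy-4-prenyl-2-(trimethylsilyl)phenyl trifluoromethanesulfonate; 20 silylated anti aldol lactone
Product: 23 (2R,3R)-5,7-dimethoxy-2-[3-methoxy-4-(methoxymethoxy)phenyl]-3-{[(2S)-2-methoxy-3-oxobutan-2-yl]oxy}-6-prenylchroman-4-one, via aryne 21 (not isolated), via potassium alkoxide 22 (not isolated)
Conditions: 11 (slight excess) and 20 premixed, KF, 18-crown-6, THF, 0 °C → rt
Reagents that add atoms: none
Why: Proposed new method: fluoride removes both trimethylsilyl groups, so 11 collapses to aryne 21 while 20 gives the proton-free alkoxide 22, whose oxygen adds to C8a; the aryl carbanion so formed at C4a attacks the lactone carbonyl, and the expelled hemiketal oxide sheds methoxide to leave the methyl ketone of the side chain in 23. The closest known reaction type is the annulation of arynes by methyl salicylates to xanthones (heteroatom addition, then intramolecular acyl capture), together with the ring expansion of β-lactams by arynes; a secondary aliphatic alkoxide paired with a lactone acceptor has not been shown. Ring C closes by a 6-exo-trig addition–elimination at the acyl carbon, helped by the short tether and by the inductively activated α-alkoxy lactone. No stereocentre is created: C2 and C3 come unchanged from 20, since no bond to either carbon is broken. The regioselectivity needed (O at C8a, acyl at C4a) is secured by the C5 methoxy group next to C4a, whose inductive pull distorts the aryne so that C8a, flanked only by C8–H, is the more linear and electrophilic end and the charge builds up ortho to oxygen. The chemoselectivity needed (acyl capture before proton capture, addition before retro-aldol cleavage) is served by the silyl ether in place of the free alcohol, by the aprotic medium and by the slow release of fluoride from solid KF at low temperature.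

Step 12
Reactants: 23 protected chromanone
Product: 24 (2R,3R)-3-hydroxy-2-(4-hydroxy-3-methoxyphenyl)-5,7-dimethoxy-6-prenylchroman-4-one
Conditions: 2 M aq HCl, MeOH, 40 °C
Reagents that add atoms: none
Why: Acid-catalysed acetal cleavage removes the aryl methoxymethyl ether and the mixed ketal on O3 in one operation without touching C2 or C3, and the prenyl group cannot cyclise to a chroman because both neighbouring oxygens are still methyl ethers.

Step 13
Reactants: 24 (2R,3R)-3-hydroxy-2-(4-hydroxy-3-methoxyphenyl)-5,7-dimethoxy-6-prenylchroman-4-one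
Product: 25 (2R,3R)-3,5-dihydroxy-2-(4-hydroxy-3-methoxyphenyl)-7-methoxy-6-prenylchroman-4-one (target)
Conditions: MgI2·OEt2, THF, 60 °C; then dilute aq HCl
Reagents that add atoms: none
Why: Chelation-directed ether cleavage: magnesium is held between the C4 carbonyl and the peri C5 methoxy oxygen and iodide removes that methyl group by SN2, while the C7 and C3' methyl ethers lack such a chelate and the non-protic medium spares the prenyl group and both stereocentres.

**Compound list**

1 | 1,3-dimethoxybenzene | COc1cccc(OC)c1 | starting material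
2 | prenyl bromide | CC(C)=CCBr | starting material
3 | 1,3-dimethoxy-2-prenylbenzene | COc1cccc(OC)c1CC=C(C)C | intermediate
4 | 2-(3,5-dimethoxy-4-prenylphenyl)-4,4,5,5-tetramethyl-1,3,2-dioxaborolane | COc1cc(B2OC(C)(C)C(C)(C)O2)cc(OC)c1CC=C(C)C | intermediate
5 | 3,5-dimethoxy-4-prenylphenol | COc1cc(O)cc(OC)c1CC=C(C)C | intermediate
6 | 3,5-dimethoxy-4-prenylphenyl N-isopropylcarbamate | COc1cc(OC(=O)NC(C)C)cc(OC)c1CC=C(C)C | intermediate
7 | N-(tert-butyldimethylsilyl) derivative of 6 | COc1cc(OC(=O)N(C(C)C)[Si](C)(C)C(C)(C)C)cc(OC)c1CC=C(C)C | intermediate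
8 | N-(tert-butyldimethylsilyl) derivative of 9 | COc1cc(OC(=O)N(C(C)C)[Si](C)(C)C(C)(C)C)c([Si](C)(C)C)c(OC)c1CC=C(C)C | intermediate
9 | 3,5-dimethoxy-4-prenyl-2-(trimethylsilyl)phenyl N-isopropylcarbamate | COc1cc(OC(=O)NC(C)C)c([Si](C)(C)C)c(OC)c1CC=C(C)C | intermediate
10 | 3,5-dimethoxy-4-prenyl-2-(trimethylsilyl)phenol | COc1cc(O)c([Si](C)(C)C)c(OC)c1CC=C(C)C | intermediate
11 | 3,5-dimethoxy-4-prenyl-2-(trimethylsilyl)phenyl trifluoromethanesulfonate | COc1cc(OS(=O)(=O)C(F)(F)F)c([Si](C)(C)C)c(OC)c1CC=C(C)C | intermediate
12 | (S)-3-chloropropane-1,2-diol | OC[C@H](O)CCl | starting material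
13 | butane-2,3-dione | CC(=O)C(C)=O | starting material
14 | (2S,5S,6S)-2-(chloromethyl)-5,6-dimethoxy-5,6-dimethyl-1,4-dioxane | ClC[C@@H]1CO[C@](C)(OC)[C@@](C)(OC)O1 | intermediate
15 | (2S,3S)-2,3-dimethoxy-2,3-dimethyl-5-methylidene-1,4-dioxane | C=C1CO[C@](C)(OC)[C@@](C)(OC)O1 | intermediate
16 | (5S,6S)-5,6-dimethoxy-5,6-dimethyl-1,4-dioxan-2-one | O=C1CO[C@](C)(OC)[C@@](C)(OC)O1 | intermediate
17 | vanillin | COc1cc(C=O)ccc1O | starting material
18 | 3-methoxy-4-(methoxymethoxy)benzaldehyde | COCOc1ccc(C=O)cc1OC | intermediate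
19 | lithium aldolate of the (3R,1'R) anti adduct | O=C1[C@@H]([C@H]([O-])c2ccc(OCOC)c(OC)c2)O[C@](C)(OC)[C@@](C)(OC)O1.[Li+] | intermediate
20 | (3R,5S,6S)-5,6-dimethoxy-3-{(R)-[3-methoxy-4-(methoxymethoxy)phenyl][(trimethylsilyl)oxy]methyl}-5,6-dimethyl-1,4-dioxan-2-one | O=C1[C@@H]([C@H](O[Si](C)(C)C)c2ccc(OCOC)c(OC)c2)O[C@](C)(OC)[C@@](C)(OC)O1 | intermediate
21 | 3,5-dimethoxy-4-prenylbenzyne (C4a≡C8a aryne) | COC1=C(CC=C(C)C)C(OC)=CC#C1 | intermediate
22 | potassium alkoxide from 20 | O=C1[C@@H]([C@H]([O-])c2ccc(OCOC)c(OC)c2)O[C@](C)(OC)[C@@](C)(OC)O1.[K+] | intermediate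
23 | (2R,3R)-5,7-dimethoxy-2-[3-methoxy-4-(methoxymethoxy)phenyl]-3-{[(2S)-2-methoxy-3-oxobutan-2-yl]oxy}-6-prenylchroman-4-one | COCOc1ccc(cc1OC)[C@H]1Oc2cc(OC)c(CC=C(C)C)c(OC)c2C(=O)[C@@H]1O[C@](C)(OC)C(C)=O | intermediate
24 | (2R,3R)-3-hydroxy-2-(4-hydroxy-3-methoxyphenyl)-5,7-dimethoxy-6-prenylchroman-4-one | COc1cc([C@H]2Oc3cc(OC)c(CC=C(C)C)c(OC)c3C(=O)[C@@H]2O)ccc1O | intermediate
25 | (2R,3R)-3,5-dihydroxy-2-(4-hydroxy-3-methoxyphenyl)-7-methoxy-6-prenylchroman-4-one | COc1cc([C@H]2Oc3cc(OC)c(CC=C(C)C)c(O)c3C(=O)[C@@H]2O)ccc1O | target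

Total steps: 13. Longest linear sequence: 8 steps (steps 1, 2, 3, 4, 5, 11, 12, 13).

**Steps most likely to fail**

1. Step 11.
   - Risks: retro-aldol cleavage of the alkoxide before it meets the aryne, proton capture by the aryl carbanion before acyl transfer, or base-induced opening of ring C after closure.
   - The fallback uses known chemistry, sets out from 11 and 18 and returns at 24.
   - Knoevenagel–Doebner condensation of 18 with malonic acid (pyridine, piperidine, heat) gives (E)-3-[3-methoxy-4-(methoxymethoxy)phenyl]acrylic acid F1.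
   - 11 and F1 with CsF in THF at 125 °C (sealed vessel) undergo the known insertion of an aryne into the C–O bond of a carboxylic acid. The carboxylate oxygen adds at C8a and the acyl group shifts to C4a under the same C5 methoxy control. This gives the 2'-hydroxychalcone F2, and any flavanone formed beside it is funnelled back through its phenoxide in the next operation.
   - NaH and MOMCl give the 2'-O-methoxymethyl chalcone F3.
   - Juliá–Colonna epoxidation (poly-L-leucine, urea–hydrogen peroxide, DBU, THF), which attacks only the enone, gives the (αR,βS)-epoxychalcone F4.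
   - Methanolic HCl removes both methoxymethyl groups, and the freed C8a phenol opens the epoxide at the benzylic carbon with inversion to give 24.

2. Step 10.
   - Risks: erosion of the anti selectivity by reversible aldolisation with the electron-rich aldehyde, or reversion of the aldolate while it is being silylated.
   - The fallback sets out from 16 and 18 and returns at 20.
   - The aldol addition is quenched with acetic acid at −78 °C and carried on without regard to the carbinol configuration as the hydroxy lactone (carbinol epimers) F5.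
   - Dess–Martin periodinane gives the β-keto lactone F6, in which the acyl group rests in the equatorial place at C3 whichever way it equilibrates.
   - Asymmetric transfer hydrogenation (RuCl(p-cymene)[(S,S)-TsDPEN], HCO2H/Et3N) sets the carbinol centre under catalyst control and gives the anti hydroxy lactone F7.
   - TMSCl and imidazole then give 20.

3. Step 2.
   - Risks: hydroboration or migration of the prenyl double bond under the iridium catalyst, or incomplete site selectivity.
   - The fallback sets out from 2, together with purchased 3,5-dimethoxyphenol, and returns at 5.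
   - TIPSCl and imidazole give (3,5-dimethoxyphenoxy)triisopropylsilane F8.
   - The bulky silyl ether shields its own ortho positions, so n-BuLi lithiates between the two methoxy groups. Alkylation with 2 gives (3,5-dimethoxy-4-prenylphenoxy)triisopropylsilane F9.
   - TBAF in THF then gives 5.

**Further compounds**

F1 | step 11 | (E)-3-[3-methoxy-4-(methoxymethoxy)phenyl]acrylic acid | COCOc1ccc(/C=C/C(=O)O)cc1OC
F2 | step 11 | (E)-1-(6-hydroxy-2,4-dimethoxy-3-prenylphenyl)-3-[3-methoxy-4-(methoxymethoxy)phenyl]prop-2-en-1-one | COCOc1ccc(/C=C/C(=O)c2c(O)cc(OC)c(CC=C(C)C)c2OC)cc1OC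
F3 | step 11 | (E)-1-[2,4-dimethoxy-6-(methoxymethoxy)-3-prenylphenyl]-3-[3-methoxy-4-(methoxymethoxy)phenyl]prop-2-en-1-one | COCOc1ccc(/C=C/C(=O)c2c(OCOC)cc(OC)c(CC=C(C)C)c2OC)cc1OC
F4 | step 11 | [2,4-dimethoxy-6-(methoxymethoxy)-3-prenylphenyl]{(2R,3S)-3-[3-methoxy-4-(methoxymethoxy)phenyl]oxiran-2-yl}methanone | COCOc1ccc(cc1OC)[C@@H]1O[C@H]1C(=O)c1c(OCOC)cc(OC)c(CC=C(C)C)c1OC
F5 | step 10 | (3R,5S,6S)-3-{hydroxy[3-methoxy-4-(methoxymethoxy)phenyl]methyl}-5,6-dimethoxy-5,6-dimethyl-1,4-dioxan-2-one (carbinol epimers) | O=C1[C@@H](C(O)c2ccc(OCOC)c(OC)c2)O[C@](C)(OC)[C@@](C)(OC)O1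
F6 | step 10 | (3R,5S,6S)-5,6-dimethoxy-3-[3-methoxy-4-(methoxymethoxy)benzoyl]-5,6-dimethyl-1,4-dioxan-2-one | O=C1[C@@H](C(=O)c2ccc(OCOC)c(OC)c2)O[C@](C)(OC)[C@@](C)(OC)O1
F7 | step 10 | (3R,5S,6S)-3-{(R)-hydroxy[3-methoxy-4-(methoxymethoxy)phenyl]methyl}-5,6-dimethoxy-5,6-dimethyl-1,4-dioxan-2-one | O=C1[C@@H]([C@H](O)c2ccc(OCOC)c(OC)c2)O[C@](C)(OC)[C@@](C)(OC)O1
F8 | step 2 | (3,5-dimethoxyphenoxy)triisopropylsilane | COc1cc(O[Si](C(C)C)(C(C)C)C(C)C)cc(OC)c1
F9 | step 2 | (3,5-dimethoxy-4-prenylphenoxy)triisopropylsilane | COc1cc(O[Si](C(C)C)(C(C)C)C(C)C)cc(OC)c1CC=C(C)C
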